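**Assumption (one line):** prostanoid numbering is used (C1 = ester carbon, C5/C6 = acetoxy carbons, C7=C8 = exocyclic alkene, C9 = ketone, C10 = C–Cl, C12 = ring carbinol); the SMILES is read as (5S,6S,7E,12R,14Z), and compounds 1, 3, 6 and 8 are taken as catalogue items.

## Retrosynthetic overview

1. Punaglandin 4 ⇐ its 7Z isomer by olefin equilibration; the 7Z isomer ⇐ a 1-octenyl-3-chloro-6-(dihydroxyalkyl)fulvene by sensitised ¹O₂ [4+2] across C9/C12, Kornblum–DeLaMare opening and acetylation. This photochemical step makes C9=O and the C12–O stereocentre, relayed from the C6–OH.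
2. Fulvene ⇐ 5-alkylidene-3-chlorocyclopent-2-enone + (Z)-oct-2-enyl barium (1,2-addition, then 1,4-dehydration; regiochemistry of the fulvene is fixed by the enone).
3. Alkylidene enone ⇐ 3-chlorocyclopent-2-enone + a C1–C7 aldehyde (aldol condensation makes C7=C8).
4. Aldehyde ⇐ 2,3-O-isopropylidene-L-threitol (from L-tartaric acid; supplies C5 and C6) + methyl acrylate (Giese addition).
5. Rings: the carbocycle is bought; the only ring formed is the transient 2,3-dioxabicyclo[2.2.1]heptene in the photochemical step, opened in the same flask.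

## Route

**Step 1**
Reactants: 1, (4S,5S)-2,2-dimethyl-1,3-dioxolane-4,5-dimethanol (2,3-O-isopropylidene-L-threitol)
Product: 2, [(4S,5R)-5-(iodomethyl)-2,2-dimethyl-1,3-dioxolan-4-yl]methanol
Conditions: I2 (1.0 equiv), PPh3 (1.0 equiv), imidazole, THF, 0 °C → rt; unreacted 1 recycled
Reagents that add atoms: iodine, II
Why: Appel-type mono-iodination; 1 is C2-symmetric, so either hydroxyl gives the same product and no stereocentre is touched.

**Step 2**
Reactants: 2; 3, methyl acrylate
Product: 4, methyl 4-[(4S,5S)-5-(hydroxymethyl)-2,2-dimethyl-1,3-dioxolan-4-yl]butanoate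
Conditions: methyl acrylate (5 equiv), Bu3SnH (slow addition), AIBN (cat.), PhH, 80 °C
Reagents that add atoms: methyl acrylate (3), C=CC(=O)OC
Why: Giese radical conjugate addition of the primary alkyl radical installs C1–C3 in one step; the radical centre is not stereogenic and the free OH is tolerated.

**Step 3**
Reactants: 4
Product: 5, methyl 4-[(4S,5R)-5-formyl-2,2-dimethyl-1,3-dioxolan-4-yl]butanoate
Conditions: (COCl)2, DMSO, CH2Cl2, −78 °C; Et3N; used crude
Reagents that add atoms: none
Why: Swern oxidation; the trans-dioxolane aldehyde is configurationally stable at low temperature.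

**Step 4**
Reactants: 6, (Z)-oct-2-en-1-ol
Product: 7, (Z)-1-chlorooct-2-ene
Conditions: NCS, Me2S, CH2Cl2, −20 → 0 °C
Reagents that add atoms: N-chlorosuccinimide, O=C1CCC(=O)N1Cl
Why: Corey–Kim allylic chlorination proceeds by SN2 on the alkoxysulfonium salt without allylic transposition or loss of Z geometry.

**Step 5**
Reactants: 8, 3-chlorocyclopent-2-en-1-one; 5
Product: 9, methyl 4-[(4S,5S)-5-[(E)-(4-chloro-2-oxocyclopent-3-en-1-ylidene)methyl]-2,2-dimethyl-1,3-dioxolan-4-yl]butanoate
Conditions: LDA, THF, −78 °C (8, 30 min); then 5, −78 °C; then MsCl, Et3N, −78 °C → rt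
Reagents that add atoms: none
Why: Kinetic α′-enolate aldol addition followed by mesylation/E1cB dehydration (aldol condensation) fixes the C7–C8 bond at the ring carbon remote from chlorine and gives the E-enone with the chain anti to C=O.

**Step 6**
Reactants: 9
Product: 10, methyl (5S,6S,7E)-7-(4-chloro-2-oxocyclopent-3-en-1-ylidene)-5,6-dihydroxyheptanoate
Conditions: AcOH–H2O–THF (3:1:1), 40 °C
Reagents that add atoms: none
Why: Acetal hydrolysis on the acid-stable dienone, done here because the later fulvene will not tolerate protic acid.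

**Step 7**
Reactants: 10; 7
Product: 11, methyl (5S,6S,7E)-7-[3-chloro-5-[(2Z)-oct-2-en-1-yl]cyclopenta-2,4-dien-1-ylidene]-5,6-dihydroxyheptanoate (fulvene; side chain syn to the ring C9–H, anti to the octenyl-bearing carbon)
Conditions: HMDS, TMSOTf (cat.), CH2Cl2, rt, concentrate (transient bis-TMS ether); (Z)-oct-2-enylbarium chloride [from 7, Rieke Ba (BaI2, lithium biphenylide), THF, −78 °C], THF, −78 °C; then MsCl, Et3N, −78 → 0 °C; citric acid, MeOH, 0 °C
Reagents that add atoms: (Z)-1-chlorooct-2-ene (7), CCCCC/C=C\CCl
Why: The allylbarium reagent adds 1,2 at its α-carbon with retention of the Z-olefin; the tertiary bis-allylic mesylate then ionises and loses the doubly allylic ring C9–H (E1-type 1,4-elimination) to give the fulvene, deliberately erasing the uncontrolled C12 centre, and the TMS ethers fall off on mild acidic work-up.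

**Step 8**
Reactants: 11
Product: 12, (7Z)-punaglandin 4, methyl (5S,6S,7Z)-5,6-diacetoxy-7-[(5R)-3-chloro-5-hydroxy-5-[(2Z)-oct-2-en-1-yl]-2-oxocyclopent-3-en-1-ylidene]heptanoate
Conditions: O2, tetraphenylporphyrin (1 mol %), CH2Cl2, −78 °C, visible light (>500 nm); then Et3N, −78 → −30 °C; then Ac2O, pyridine, DMAP (cat.), −30 → 0 °C
Reagents that add atoms: dioxygen, O=O; acetic anhydride, CC(=O)OC(C)=O
Why: Proposed new method: a hydroxyl-directed, face-selective ¹O₂ [4+2] on a 6-(α-hydroxyalkyl)fulvene with in situ Kornblum–DeLaMare opening. Allylic 1,3-strain against the ring C9 side holds C6–H in the fulvene plane, so the C6–OH sits on one face (C5 chain on the other) and hydrogen-bonds the incoming ¹O₂; suprafacial addition across the only cisoid diene (C9/C12) puts both oxygens on that face, which for the 6S fulvene corresponds to 12R. Et3N then removes the single bridgehead H (C9) and O–O heterolysis gives C9=O and the C12 alkoxide, and the two secondary OH groups are acetylated in the same flask while the tertiary OH is left free. The closest known reactions are hydroxy-directed ¹O₂ ene and [4+2] reactions of chiral allylic alcohols and dienols, ¹O₂ addition to fulvenes, and the Kornblum–DeLaMare rearrangement of cyclopentadiene endoperoxides.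

**Step 9**
Reactants: 12
Product: 13, punaglandin 4, methyl (5S,6S,7E)-5,6-diacetoxy-7-[(5R)-3-chloro-5-hydroxy-5-[(2Z)-oct-2-en-1-yl]-2-oxocyclopent-3-en-1-ylidene]heptanoate
Conditions: I2 (5 mol %), CH2Cl2, rt, ambient visible light; aq. Na2S2O3; residual 12 recycled
Reagents that add atoms: none
Why: Iodine-atom addition–elimination equilibrates the conjugated exocyclic enone to the 7E isomer, which I expect (not verified) to be the more stable one with the chain away from the C9 carbonyl; the isolated 14Z alkene reacts much more slowly and no stereocentre is involved.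

## Compound list

1 | (4S,5S)-2,2-dimethyl-1,3-dioxolane-4,5-dimethanol | OC[C@@H]1OC(C)(C)O[C@H]1CO | starting material
2 | [(4S,5R)-5-(iodomethyl)-2,2-dimethyl-1,3-dioxolan-4-yl]methanol | OC[C@@H]1OC(C)(C)O[C@H]1CI | intermediate
3 | methyl acrylate | C=CC(=O)OC | starting material
4 | methyl 4-[(4S,5S)-5-(hydroxymethyl)-2,2-dimethyl-1,3-dioxolan-4-yl]butanoate | OC[C@@H]1OC(C)(C)O[C@H]1CCCC(=O)OC | intermediate
5 | methyl 4-[(4S,5R)-5-formyl-2,2-dimethyl-1,3-dioxolan-4-yl]butanoate | O=C[C@@H]1OC(C)(C)O[C@H]1CCCC(=O)OC | intermediate
6 | (Z)-oct-2-en-1-ol | CCCCC/C=C\CO | starting material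
7 | (Z)-1-chlorooct-2-ene | CCCCC/C=C\CCl | intermediate
8 | 3-chlorocyclopent-2-en-1-one | O=C1C=C(Cl)CC1 | starting material
9 | methyl 4-[(4S,5S)-5-[(E)-(4-chloro-2-oxocyclopent-3-en-1-ylidene)methyl]-2,2-dimethyl-1,3-dioxolan-4-yl]butanoate | O=C1C=C(Cl)C/C1=C\[C@@H]1OC(C)(C)O[C@H]1CCCC(=O)OC | intermediate
10 | methyl (5S,6S,7E)-7-(4-chloro-2-oxocyclopent-3-en-1-ylidene)-5,6-dihydroxyheptanoate | O=C1C=C(Cl)C/C1=C\[C@H](O)[C@@H](O)CCCC(=O)OC | intermediate
11 | methyl (5S,6S,7E)-7-[3-chloro-5-[(2Z)-oct-2-en-1-yl]cyclopenta-2,4-dien-1-ylidene]-5,6-dihydroxyheptanoate | CCCCC/C=C\CC1=CC(Cl)=C/C1=C\[C@H](O)[C@@H](O)CCCC(=O)OC | intermediate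
12 | (7Z)-punaglandin 4 | CCCCC/C=C\C[C@@]1(O)C=C(Cl)C(=O)/C1=C\[C@H](OC(C)=O)[C@H](CCCC(=O)OC)OC(C)=O | intermediate
13 | punaglandin 4 | CCCCC/C=C\C[C@@]1(O)C=C(Cl)C(=O)/C1=C/[C@H](OC(C)=O)[C@H](CCCC(=O)OC)OC(C)=O | target

## Step count and risks

Total steps: 9. Longest linear sequence: 8 (1 → 2 → 4 → 5 → 9 → 10 → 11 → 12 → 13; step 4 is a one-step side branch).

Three steps most likely to fail:

1. **Step 8 (proposed new step).** The C6 stereocentre is three bonds from the reacting diene, so facial selectivity may be only moderate, and the C5–OH could compete as a director. The fulvene endoperoxide can also rearrange thermally before base opens it, and the 7Z γ-hydroxy dienone can close to a hemiketal before acetylation.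
   Fallback (known chemistry): set C12 on the ring before the side chain is attached. Add the octenylbarium reagent anti to the silyloxy group of an enantiopure 3-chloro-4-silyloxycyclopent-2-enone (1,3-induction), desilylate and oxidise to 2-chloro-4-hydroxy-4-octenylcyclopent-2-enone, then join to aldehyde 5 by aldol/E1cB dehydration, remove the acetonide with aqueous AcOH and acetylate.

2. **Step 9.** The E:Z equilibrium ratio is not known and may be modest, and iodine could slowly scramble the 14Z alkene or trigger SN2′ loss of the allylic acetate.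
   Fallback: replace catalytic equilibration by a discrete addition–elimination through an sp³ C7. Add PhSH (Et3N) conjugately at C7, oxidise to the sulfoxide with NaIO4, and eliminate thermally (syn) to re-form the enone as the E isomer; competing addition at C11 would have to be checked.

3. **Step 7.** The barium reagent may enolise the acidic C9–H2 instead of adding, and the elimination could give the exocyclic C12=C13 triene instead of the fulvene. Any water present would divert the cation to the transposed enone with loss of HCl.
   Fallback: reverse the order. Add the octenylbarium reagent to 3-chlorocyclopent-2-enone (8) itself, dehydrate to 1-octenyl-3-chlorocyclopentadiene, and build the fulvene by amine-mediated (pyrrolidine/MeOH) condensation with aldehyde 5. The regioisomeric fulvene would be separated and the diol released afterwards.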